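**Retrosynthetic overview**
1. Target 15 ⇐ methyl ester 14 by saponification.
2. The benzoate ring of 14 is opened by a retro-[4+2]: the ring carbon carrying the side chain and the phenol carbon come from the ketene bis-silyl acetal of acid 7; the other four ring carbons and the ester come from methyl coumalate 8 (Diels–Alder, then loss of CO2 and Me3SiOH).
3. Acid 7 ⇐ allylic bromide 4 + acetic acid dianion; 4 ⇐ alcohol 3 ⇐ acid 2.
4. Acid 2 ⇐ (−)-copalic acid 1 by moving the 8(17) alkene to 8(9); C5, C10 and the 13E alkene are bought.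
5. Ring order: the trans-decalin (rings A/B) is bought intact; the aromatic ring is the only ring made, in step 5.

Assumption: (−)-copalic acid (ent-labda-8(17),13E-dien-15-oic acid, the main diterpene acid of commercial copaiba oleoresin) is bought as an isolated natural product, though as an isolated compound it is a specialty item rather than a bulk chemical; the target's (5R,10R) decalin is the ent-labdane series, which copalic acid supplies directly. Labdane numbering is used for positions.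

**Step 1**
Reactants: 1 (−)-copalic acid
Product: 2 ent-labda-8,13E-dien-15-oic acid
Conditions: p-TsOH·H2O (0.2 equiv), toluene, 80 °C; AgNO3–SiO2 chromatography
Reagents that add atoms: none
Why: Acid-catalysed alkene isomerisation through the tertiary C8 cation equilibrates the exocyclic alkene to the most substituted 8(9) position, which deletes the C9 stereocentre while C5, C10 and the deactivated conjugated 13E alkene stay untouched.

**Step 2**
Reactants: 2 ent-labda-8,13E-dien-15-oic acid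
Product: 3 ent-labda-8,13E-dien-15-ol
Conditions: LiAlH4, Et2O, 0 °C → rt; Fieser work-up
Reagents that add atoms: none
Why: Hydride reduction of the β,β-disubstituted enoic acid is 1,2-selective and gives the allylic alcohol with both alkenes and the E geometry intact.

**Step 3**
Reactants: 3 ent-labda-8,13E-dien-15-ol
Product: 4 ent-15-bromolabda-8,13E-diene
Conditions: CBr4, PPh3, CH2Cl2, 0 °C; used crude
Reagents that add atoms: tetrabromomethane, BrC(Br)(Br)Br
Why: The Appel reaction turns the primary allylic alcohol into the bromide by SN2 on the alkoxyphosphonium under neutral conditions, so the acid-sensitive tetrasubstituted alkene and the E alkene survive.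

**Step 4**
Reactants: 4 ent-15-bromolabda-8,13E-diene; 5 acetic acid
Product: 7 2-(ent-labda-8,13E-dien-15-yl)acetic acid, via dilithium acetate enediolate 6 (not isolated)
Conditions: 5, LDA (2 equiv per 5), THF–DMPU, 0 → 40 °C; then 4, 0 °C → rt; cold 1 M HCl to pH 4
Reagents that add atoms: none
Why: SN2 alkylation of the carboxylic acid dianion at the unhindered primary allylic carbon adds the two carbons that become the side-chain-bearing and phenol carbons of the arene, without touching the E alkene.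

**Step 5**
Reactants: 7 2-(ent-labda-8,13E-dien-15-yl)acetic acid; 8 methyl coumalate
Product: 14 methyl 3-(ent-labda-8,13E-dien-15-yl)-4-hydroxybenzoate, via dilithium enediolate 9 (not isolated), via bis-silyl ketene acetal 10 (not isolated), via bicyclic lactone adduct 11 (not isolated), via silyloxy cyclohexadiene 12 (not isolated), via aryl silyl ether 13 (not isolated)
Conditions: LDA (2.2 equiv), THF, −78 → 0 °C; TMSCl (2.5 equiv), −78 °C → rt; evaporate, hexane, filter; 8 (1.5 equiv), toluene, 100 °C; then K2CO3 (cat.), THF/H2O, rt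
Reagents that add atoms: chlorotrimethylsilane, C[Si](C)(C)Cl (its silicon sits only in 10–13 and is lost before 14)
Why: In this inverse-electron-demand Diels–Alder reaction the nucleophilic carbon of the ketene acetal bonds to C6 of the electron-poor 2-pyrone, and retro-Diels–Alder loss of CO2 followed by loss of Me3SiOH aromatises to the 3-alkyl-4-oxygenated benzoate with no stereocentre made or touched.

**Step 6**
Reactants: 14 methyl 3-(ent-labda-8,13E-dien-15-yl)-4-hydroxybenzoate
Product: 15 3-(ent-labda-8,13E-dien-15-yl)-4-hydroxybenzoic acid (CNP0264988.2)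
Conditions: LiOH·H2O, THF/MeOH/H2O, 50 °C; then cold 1 M HCl to pH 3
Reagents that add atoms: lithium hydroxide, [Li+].[OH-]
Why: Ester saponification frees the acid under basic conditions that the ortho-allyl phenol tolerates, and the brief cold acidification avoids acid-catalysed chroman formation.

**Compound list**
(Dec = (4aR,8aR)-2,5,5,8a-tetramethyl-3,4,4a,5,6,7,8,8a-octahydronaphthalen-1-yl)

1 | (−)-copalic acid, (2E)-3-methyl-5-[(1R,4aR,8aR)-5,5,8a-trimethyl-2-methylidenedecahydronaphthalen-1-yl]pent-2-enoic acid | C=C1[C@@H](CC/C(C)=C/C(=O)O)[C@]2(C)CCCC(C)(C)[C@H]2CC1 | starting material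
2 | (2E)-3-methyl-5-Dec-pent-2-enoic acid (ent-labda-8,13E-dien-15-oic acid) | CC1=C(CC/C(C)=C/C(=O)O)[C@]2(C)CCCC(C)(C)[C@H]2CC1 | intermediate
3 | (2E)-3-methyl-5-Dec-pent-2-en-1-ol | CC1=C(CC/C(C)=C/CO)[C@]2(C)CCCC(C)(C)[C@H]2CC1 | intermediate
4 | (2E)-1-bromo-3-methyl-5-Dec-pent-2-ene | CC1=C(CC/C(C)=C/CBr)[C@]2(C)CCCC(C)(C)[C@H]2CC1 | intermediate
5 | acetic acid | CC(=O)O | starting material
6 | dilithium ethene-1,1-bis(olate) (acetic acid dianion) | [Li+].[Li+].C=C([O-])[O-] | intermediate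
7 | (4E)-5-methyl-7-Dec-hept-4-enoic acid | CC1=C(CC/C(C)=C/CCC(=O)O)[C@]2(C)CCCC(C)(C)[C@H]2CC1 | intermediate
8 | methyl coumalate (methyl 2-oxo-2H-pyran-5-carboxylate) | COC(=O)C1=COC(=O)C=C1 | starting material
9 | dilithium (4E)-5-methyl-7-Dec-hepta-1,4-diene-1,1-bis(olate) (dianion of 7) | [Li+].[Li+].CC1=C(CC/C(C)=C/CC=C([O-])[O-])[C@]2(C)CCCC(C)(C)[C@H]2CC1 | intermediate
10 | (4E)-5-methyl-7-Dec-1,1-bis(trimethylsilyloxy)hepta-1,4-diene | CC1=C(CC/C(C)=C/CC=C(O[Si](C)(C)C)O[Si](C)(C)C)[C@]2(C)CCCC(C)(C)[C@H]2CC1 | intermediate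
11 | methyl 7-[(2E)-3-methyl-5-Dec-pent-2-en-1-yl]-3-oxo-8,8-bis(trimethylsilyloxy)-2-oxabicyclo[2.2.2]oct-5-ene-6-carboxylate (transient diastereomer mixture) | CC1=C(CC/C(C)=C/CC3C4OC(=O)C(C=C4C(=O)OC)C3(O[Si](C)(C)C)O[Si](C)(C)C)[C@]2(C)CCCC(C)(C)[C@H]2CC1 | intermediate
12 | methyl 3-[(2E)-3-methyl-5-Dec-pent-2-en-1-yl]-4,4-bis(trimethylsilyloxy)cyclohexa-1,5-diene-1-carboxylate | CC1=C(CC/C(C)=C/CC3C=C(C(=O)OC)C=CC3(O[Si](C)(C)C)O[Si](C)(C)C)[C@]2(C)CCCC(C)(C)[C@H]2CC1 | intermediate
13 | methyl 3-[(2E)-3-methyl-5-Dec-pent-2-en-1-yl]-4-(trimethylsilyloxy)benzoate | CC1=C(CC/C(C)=C/Cc3cc(C(=O)OC)ccc3O[Si](C)(C)C)[C@]2(C)CCCC(C)(C)[C@H]2CC1 | intermediate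
14 | methyl 4-hydroxy-3-[(2E)-3-methyl-5-Dec-pent-2-en-1-yl]benzoate | CC1=C(CC/C(C)=C/Cc3cc(C(=O)OC)ccc3O)[C@]2(C)CCCC(C)(C)[C@H]2CC1 | intermediate
15 | 4-hydroxy-3-[(2E)-3-methyl-5-Dec-pent-2-en-1-yl]benzoic acid | CC1=C(CC/C(C)=C/Cc2cc(C(=O)O)ccc2O)[C@]2(C)CCCC(C)(C)[C@H]2CC1 | target

**Total step count:** 6. **Longest linear sequence:** 6 steps (1 → 15).

**Steps most likely to fail**

Step 1. The equilibration may stop at a mixture with the Δ7 isomer, or the C8 cation may rearrange. The fallback sets out from 1 and rejoins at 3. Acid 1 is O-methylated (MeI, K2CO3, DMF) to methyl copalate F1. F1 is isomerised by reversible HI addition–elimination (57% HI cat., benzene, 80 °C) to methyl ent-labda-8,13E-dien-15-oate F2, a neutral ester that separates from residual isomers on AgNO3–silica more easily than the acid. DIBAL-H (CH2Cl2, −78 °C) then reduces F2 directly to 3.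

Step 4. The poorly soluble, strongly basic dianion may give E2 or SN2′ products from 4. The fallback sets out from 4 and rejoins at 7. Sodium diethyl malonate (NaH, diethyl malonate, THF–DMF, 0 °C → rt), a soft nucleophile, gives diethyl 2-(ent-labda-8,13E-dien-15-yl)malonate F3. KOH in EtOH/H2O at reflux, then cold acidification, gives 2-(ent-labda-8,13E-dien-15-yl)malonic acid F4. Heating F4 in pyridine at 110 °C decarboxylates it to 7.

Step 5. The hindered, moisture-sensitive ketene acetal may hydrolyse or only add in Michael fashion instead of closing the ring. The fallback sets out from 4 and rejoins at 15, keeping the pyrone cycloaddition but with an alkyne dienophile. Lithium ethoxyacetylide (ethoxyacetylene, n-BuLi, THF–HMPA, −78 → 0 °C) is alkylated by 4 to the ynol ether 1-ethoxy-2-(ent-labda-8,13E-dien-15-yl)ethyne F5. With 8 in toluene at 70–80 °C (kept below the retro-ene temperature of the ynol ether), F5 gives the bicyclic lactone adduct F6. F6 loses CO2 to give methyl 4-ethoxy-3-(ent-labda-8,13E-dien-15-yl)benzoate F7. NaSEt in DMF at 130 °C cleaves the ethyl ether and the methyl ester together and gives 15 after cold acidification.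

**Further compounds**
F1 | step 1 | methyl (2E)-3-methyl-5-[(1R,4aR,8aR)-5,5,8a-trimethyl-2-methylidenedecahydronaphthalen-1-yl]pent-2-enoate (methyl copalate) | C=C1[C@@H](CC/C(C)=C/C(=O)OC)[C@]2(C)CCCC(C)(C)[C@H]2CC1
F2 | step 1 | methyl (2E)-3-methyl-5-Dec-pent-2-enoate (methyl ent-labda-8,13E-dien-15-oate) | CC1=C(CC/C(C)=C/C(=O)OC)[C@]2(C)CCCC(C)(C)[C@H]2CC1
F3 | step 4 | diethyl 2-[(2E)-3-methyl-5-Dec-pent-2-en-1-yl]propanedioate | CC1=C(CC/C(C)=C/CC(C(=O)OCC)C(=O)OCC)[C@]2(C)CCCC(C)(C)[C@H]2CC1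
F4 | step 4 | 2-[(2E)-3-methyl-5-Dec-pent-2-en-1-yl]propanedioic acid | CC1=C(CC/C(C)=C/CC(C(=O)O)C(=O)O)[C@]2(C)CCCC(C)(C)[C@H]2CC1
F5 | step 5 | (4aR,8aR)-1-[(3E)-7-ethoxy-3-methylhept-3-en-6-yn-1-yl]-2,5,5,8a-tetramethyl-3,4,4a,5,6,7,8,8a-octahydronaphthalene | CC1=C(CC/C(C)=C/CC#COCC)[C@]2(C)CCCC(C)(C)[C@H]2CC1
F6 | step 5 | methyl 8-ethoxy-7-[(2E)-3-methyl-5-Dec-pent-2-en-1-yl]-3-oxo-2-oxabicyclo[2.2.2]octa-5,7-diene-6-carboxylate | CC1=C(CC/C(C)=C/CC3=C(OCC)C4C=C(C(=O)OC)C3OC4=O)[C@]2(C)CCCC(C)(C)[C@H]2CC1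
F7 | step 5 | methyl 4-ethoxy-3-[(2E)-3-methyl-5-Dec-pent-2-en-1-yl]benzoate | CC1=C(CC/C(C)=C/Cc3cc(C(=O)OC)ccc3OCC)[C@]2(C)CCCC(C)(C)[C@H]2CC1
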